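**Plan**

1. Retrosynthesis: the C4–O benzoate bond (esterification with inversion), the C3–O bond (enol ether oxidation) and the C2–O bond (oxa-Michael) are cut in turn. This uncovers an achiral p-quinol, whose C1–OH comes from oxidative dearomatization of a phenol and whose C7–O benzoate comes from acylation of 4-hydroxybenzyl alcohol.
2. Forward: the carbocycle is the benzene ring of the starting phenol and is never opened. The only ring closed is a temporary 1,3-dioxolane across C1–C2, whose acetal carbon comes from isobutyraldehyde and which is hydrolysed in the last step.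
3. Enabling feature: carbinol C1 (bearing C7) lies para to oxygenated C4, between the arms C2–C3 and C6=C5. The ring is therefore a latent 4-hydroxycyclohexa-2,5-dienone with a mirror plane through C1 and C4, and the cis C1–OH/C2–OH pair can be bridged by one acetal carbon into a five-membered ring.
4. Stereochemistry: C1 and C2 are set together by a chiral phosphoric acid (choice of enone arm) and the cis ring fusion. C3 is set by substrate control in a Rubottom oxidation (anti to C2–O). C4 is set by Luche reduction followed by Mitsunobu inversion.

Key step: step 4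

Locants throughout are those of the target: C1 is the tertiary carbinol carrying the exocyclic CH2 (C7), C2 and C3 are the secondary carbinols, C4 carries the ring benzoate, and C5=C6 is the alkene.

Assumption: the sense of induction of the phosphoric acid on this quinol is not predicted here; the (S)-configured catalyst is written for the arm shown, and the (R)-catalyst is to be used if closure occurs on the opposite arm.

Remark: 4-hydroxybenzyl benzoate expels benzoate from its phenoxide (p-quinone methide formation), so it is never exposed to aqueous base, and the dearomatization is run under acidic hypervalent iodine conditions.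

**Route**

Step 1
Reactants: 1 4-hydroxybenzyl alcohol; 2 benzoyl chloride
Product: 3 4-(benzoyloxymethyl)phenyl benzoate
Conditions: 2 (2.3 equiv), Et3N, 4-(dimethylamino)pyridine (catalytic), CH2Cl2, 0 °C to rt
Reagents that add atoms: none
Why: Acylation with an acid chloride under nucleophilic catalysis esterifies both the phenol and the primary benzylic alcohol, so no chemoselectivity is needed at this stage and no stereocenter is formed.

Step 2
Reactants: 3 4-(benzoyloxymethyl)phenyl benzoate
Product: 4 4-hydroxybenzyl benzoate
Conditions: pyrrolidine (1.1 equiv), THF, 0 °C to rt; then aqueous citric acid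
Reagents that add atoms: none
Why: Chemoselective aminolysis, in which the aryl ester with its phenoxide leaving group reacts with the amine far faster than the alkyl ester, while the aprotic medium, the near-stoichiometric amine and the acidic quench keep the liberated phenol from ionising and losing the benzylic benzoate.

Step 3
Reactants: 4 4-hydroxybenzyl benzoate
Product: 5 (1-hydroxy-4-oxocyclohexa-2,5-dien-1-yl)methyl benzoate (achiral p-quinol)
Conditions: PhI(OAc)2, MeCN/H2O (3:1), 0 °C
Reagents that add atoms: water, O
Why: Hypervalent iodine oxidative dearomatization of a para-alkylphenol, in which ligand exchange at iodine and attack of water at the para carbon give the p-quinol under acidic conditions that avoid the benzoate-expelling phenoxide; the product is achiral.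

Step 4
Reactants: 5 (1-hydroxy-4-oxocyclohexa-2,5-dien-1-yl)methyl benzoate; 6 isobutyraldehyde
Product: 8 cis-fused dioxolane enone (1S,2S; acetal carbon R), via isobutyraldehyde hemiacetal 7 (not isolated)
Conditions: (S)-3,3'-bis(2,4,6-triisopropylphenyl)-1,1'-binaphthyl-2,2'-diyl hydrogen phosphate (5 mol %), N,N'-bis[3,5-bis(trifluoromethyl)phenyl]thiourea (5 mol %), 6 (3 equiv), 4 Å molecular sieves, ClCH2CH2Cl, 45 °C
Reagents that add atoms: none
Why: The tertiary hydroxyl of 5 adds reversibly to 6 to give the rapidly epimerising hemiacetal 7, and the bifunctional phosphoric acid, hydrogen-bonded to the hemiacetal OH and the dienone carbonyl, delivers the hemiacetal oxygen to one of the two enantiotopic beta carbons (C2); the closest known reaction type is the chiral Brønsted acid catalysed desymmetrizing acetalization/oxa-Michael cascade of p-quinols and p-peroxyquinols with aldehydes. The 1,3-dioxolane closes in a 5-exo-trig mode by O–C2 bond formation and can only be cis-fused, so C2 is fixed relative to C1 by the five-membered tether. C1 becomes stereogenic only through the choice of arm, so the catalyst sets the absolute configuration of C1 and C2 together, in a process that is both a dynamic resolution of the hemiacetal and a desymmetrization; the acetal carbon should settle with isopropyl on the convex (exo) face and is lost at the end. The step needs enantiotopic-group selectivity and chemoselectivity: the mirror plane through C1 and C4 makes the two arms differ only inside the catalyst pocket, and 5 has a single nucleophilic OH, an inert benzoate and, after one addition, a beta-alkoxy ketone that cannot add a second time.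

Step 5
Reactants: 8 cis-fused dioxolane enone
Product: 9 4-triethylsilyloxy-3,5-diene (silyl dienol ether)
Conditions: TESOTf, Et3N, CH2Cl2, −78 °C; non-aqueous work-up, used crude
Reagents that add atoms: triethylsilyl trifluoromethanesulfonate, CC[Si](CC)(CC)OS(=O)(=O)C(F)(F)F
Why: Soft enolization with a silyl triflate and a tertiary amine removes a proton from C3, the only position with acidic alpha hydrogens because C1 is quaternary, and gives the cross-conjugated silyloxydiene without a free enolate, so the C2 oxygen is not lost by E1cB retro-oxa-Michael.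

Step 6
Reactants: 9 silyl dienol ether
Product: 11 C3-triethylsilyloxy enone (1S,2S,3S), via silyloxy epoxide 10 (not isolated)
Conditions: mCPBA, NaHCO3, CH2Cl2, −20 to 0 °C
Reagents that add atoms: 3-chloroperoxybenzoic acid (mCPBA), OOC(=O)c1cccc(Cl)c1
Why: Rubottom oxidation, in which the peracid epoxidizes the electron-rich enol ether alkene C3=C4 rather than C5=C6, on the face anti to the allylic C2–O bond and the dioxolane ring, and opening of epoxide 10 with 1,4-silyl transfer gives the alpha-silyloxy ketone with C3–O trans to C2–O.

Step 7
Reactants: 11 C3-triethylsilyloxy enone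
Product: 12 3,4-trans allylic alcohol (1S,2S,3R,4S)
Conditions: NaBH4, CeCl3·7H2O, MeOH, −78 °C
Reagents that add atoms: none
Why: Luche 1,2-reduction of the enone, in which axial hydride delivery to the half-chair that keeps the C3 silyloxy group and C7 pseudoequatorial should place the new C4 hydroxyl trans to the C3 oxygen.

Step 8
Reactants: 12 3,4-trans allylic alcohol; 13 benzoic acid
Product: 15 fully protected dibenzoate (1S,2S,3R,4R), via C4 alkoxyphosphonium benzoate 14 (not isolated)
Conditions: PPh3, DIAD, THF, 0 °C to rt
Reagents that add atoms: none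
Why: Mitsunobu esterification, in which benzoate displaces the alkoxyphosphonium group of 14 in an SN2 reaction with inversion at allylic C4, placing the ring benzoate cis to the C3 oxygen, while SN2' attack at C6 is disfavoured by the adjacent quaternary C1.

Step 9
Reactants: 15 fully protected dibenzoate
Product: 17 target CNP0217467.1 (1S,2S,3S,4R), via C3 alcohol acetal 16 (not isolated)
Conditions: TFA/H2O (9:1), CH2Cl2, 0 °C to rt
Reagents that add atoms: none
Why: Acid-catalysed hydrolysis, in which the triethylsilyl ether cleaves first and the aldehyde-derived dioxolane then opens through the oxocarbenium ion at the acetal carbon, so no bond to C1, C2 or C3 is broken and all four stereocenters are retained, while both benzoates survive the non-basic medium.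

**Compound list**

1 | 4-hydroxybenzyl alcohol | OCc1ccc(O)cc1 | starting material
2 | benzoyl chloride | O=C(Cl)c1ccccc1 | starting material
3 | 4-(benzoyloxymethyl)phenyl benzoate | O=C(OCc1ccc(OC(=O)c2ccccc2)cc1)c1ccccc1 | intermediate
4 | 4-hydroxybenzyl benzoate | O=C(OCc1ccc(O)cc1)c1ccccc1 | intermediate
5 | (1-hydroxy-4-oxocyclohexa-2,5-dien-1-yl)methyl benzoate, achiral p-quinol | O=C(OCC1(O)C=CC(=O)C=C1)c1ccccc1 | intermediate
6 | isobutyraldehyde (2-methylpropanal) | CC(C)C=O | starting material
7 | [1-(1-hydroxy-2-methylpropoxy)-4-oxocyclohexa-2,5-dien-1-yl]methyl benzoate, hemiacetal with a configurationally labile hemiacetal carbon | O=C(OCC1(OC(O)C(C)C)C=CC(=O)C=C1)c1ccccc1 | intermediate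
8 | [(2R,3aS,7aS)-5-oxo-2-(propan-2-yl)-3a,4,5,7a-tetrahydro-2H-1,3-benzodioxol-7a-yl]methyl benzoate; cis-fused dioxolane enone, (1S,2S) in target locants, isopropyl exo | O=C(OC[C@@]1(O[C@H](C(C)C)O2)C=CC(=O)C[C@@H]12)c1ccccc1 | intermediate
9 | [(2R,3aS,7aS)-2-(propan-2-yl)-5-(triethylsilyloxy)-3a,7a-dihydro-2H-1,3-benzodioxol-7a-yl]methyl benzoate; silyl dienol ether with C3=C4 and C5=C6 alkenes | O=C(OC[C@@]1(O[C@H](C(C)C)O2)C=CC(O[Si](CC)(CC)CC)=C[C@@H]12)c1ccccc1 | intermediate
10 | 3,4-epoxide of 9, (1S,2S,3S,4S); oxirane oxygen on the ring face opposite the dioxolane oxygens, C4 carrying OSiEt3 | O=C(OC[C@@]1(O[C@H](C(C)C)O2)C=C[C@@]3(O[Si](CC)(CC)CC)O[C@H]3[C@@H]12)c1ccccc1 | intermediate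
11 | [(2R,3aS,4S,7aS)-5-oxo-2-(propan-2-yl)-4-(triethylsilyloxy)-3a,4,5,7a-tetrahydro-2H-1,3-benzodioxol-7a-yl]methyl benzoate; (1S,2S,3S), C3–O trans to C2–O | O=C(OC[C@@]1(O[C@H](C(C)C)O2)C=CC(=O)[C@@H](O[Si](CC)(CC)CC)[C@@H]12)c1ccccc1 | intermediate
12 | [(2R,3aS,4R,5S,7aS)-5-hydroxy-2-(propan-2-yl)-4-(triethylsilyloxy)-3a,4,5,7a-tetrahydro-2H-1,3-benzodioxol-7a-yl]methyl benzoate; (1S,2S,3R,4S), C4–OH trans to C3–O | O=C(OC[C@@]1(O[C@H](C(C)C)O2)C=C[C@H](O)[C@@H](O[Si](CC)(CC)CC)[C@@H]12)c1ccccc1 | intermediate
13 | benzoic acid | OC(=O)c1ccccc1 | starting material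
14 | C4-O-triphenylphosphonium derivative of 12 as its benzoate salt, (1S,2S,3S,4S) | O=C(OC[C@@]1(O[C@H](C(C)C)O2)C=C[C@H](O[P+](c3ccccc3)(c3ccccc3)c3ccccc3)[C@@H](O[Si](CC)(CC)CC)[C@@H]12)c1ccccc1.[O-]C(=O)c1ccccc1 | intermediate
15 | (2R,3aS,4R,5R,7aS)-7a-(benzoyloxymethyl)-2-(propan-2-yl)-4-(triethylsilyloxy)-3a,4,5,7a-tetrahydro-2H-1,3-benzodioxol-5-yl benzoate; (1S,2S,3R,4R), C4–OBz cis to C3–O | O=C(OC[C@@]1(O[C@H](C(C)C)O2)C=C[C@@H](OC(=O)c3ccccc3)[C@@H](O[Si](CC)(CC)CC)[C@@H]12)c1ccccc1 | intermediate
16 | (2R,3aS,4R,5R,7aS)-7a-(benzoyloxymethyl)-4-hydroxy-2-(propan-2-yl)-3a,4,5,7a-tetrahydro-2H-1,3-benzodioxol-5-yl benzoate; (1S,2S,3R,4R) | O=C(OC[C@@]1(O[C@H](C(C)C)O2)C=C[C@@H](OC(=O)c3ccccc3)[C@@H](O)[C@@H]12)c1ccccc1 | intermediate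
17 | [(1S,2S,3S,4R)-4-(benzoyloxy)-1,2,3-trihydroxycyclohex-5-en-1-yl]methyl benzoate, CNP0217467.1 | O=C(OC[C@@]1(O)C=C[C@@H](OC(=O)c2ccccc2)[C@@H](O)[C@@H]1O)c1ccccc1 | target

**Step count and risks**

Total step count: 9. Longest linear sequence: 9 steps (1 to 17).

The three steps most likely to fail:

Step 4. The catalyst may discriminate the two enantiotopic enone arms only weakly when C1 carries a benzoyloxymethyl group, which is a second hydrogen-bond acceptor. Closure may also stall because the hemiacetal of a tertiary alcohol is sparsely populated. The fallback replaces asymmetric catalysis by resolution and sets out from 5 and 6. The same acetalization/oxa-Michael cascade is run with achiral diphenyl phosphate to give the racemic cis-fused acetal. The enantiomers are separated by preparative chromatography on a chiral stationary phase, and the wanted one is 8, where the route is rejoined. The enantiomeric acetal enone F1 is returned to 5 by reversal of the cascade (catalytic DBU in wet acetonitrile, retro-oxa-Michael then loss of isobutyraldehyde) and recycled.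

Step 6 (together with the enolization of step 5). The peracid may attack the enol ether from the face syn to the dioxolane, or the C2 oxygen may be lost by E1cB elimination during enolization. The fallback replaces enol ether oxidation by osmylation of a diene and sets out from 8. Luche reduction (NaBH4, CeCl3·7H2O, MeOH, −78 °C) gives the allylic alcohol F2 as a mixture of C4 epimers, which is of no consequence. Syn-dehydration with the Burgess reagent (methyl N-(triethylammoniosulfonyl)carbamate, toluene, 60 °C) can only remove a hydrogen from C3 and gives the diene acetal F3. Catalytic OsO4 with N-methylmorpholine N-oxide should dihydroxylate the C3=C4 alkene from the face opposite the dioxolane, because C5=C6 is shielded on both faces by quaternary C1, and gives the diol F4 with both new hydroxyls anti to the acetal oxygens. Benzoylation of the less hindered allylic C4 hydroxyl with 2 (2,4,6-collidine, CH2Cl2, −40 °C) gives 16, where the route is rejoined; 16 is isolated here and then taken through the hydrolysis conditions of step 9 to 17.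

Step 7. Hydride may be delivered from the other face, through equatorial attack or through the conformer with an axial silyloxy group, giving the 3,4-cis alcohol or a mixture of epimers. The fallback replaces reduction-inversion by acylation with retention and sets out from 11. The 3,4-cis alcohol F5 is benzoylated directly with 2 (pyridine, catalytic 4-(dimethylamino)pyridine, CH2Cl2, 0 °C) to give 15, where the route is rejoined. If both epimers form, they are separated, 12 goes through step 8, and the two streams converge on 15.

**Further compounds**

F1 | step 4 | [(2S,3aR,7aR)-5-oxo-2-(propan-2-yl)-3a,4,5,7a-tetrahydro-2H-1,3-benzodioxol-7a-yl]methyl benzoate, enantiomer of 8 | O=C(OC[C@]1(O[C@@H](C(C)C)O2)C=CC(=O)C[C@H]12)c1ccccc1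
F2 | step 6 | [(2R,3aS,7aS)-5-hydroxy-2-(propan-2-yl)-3a,4,5,7a-tetrahydro-2H-1,3-benzodioxol-7a-yl]methyl benzoate, mixture of epimers at the carbinol carbon (target C4) | O=C(OC[C@@]1(O[C@H](C(C)C)O2)C=CC(O)C[C@@H]12)c1ccccc1
F3 | step 6 | [(2R,3aS,7aS)-2-(propan-2-yl)-3a,7a-dihydro-2H-1,3-benzodioxol-7a-yl]methyl benzoate, diene acetal | O=C(OC[C@@]1(O[C@H](C(C)C)O2)C=CC=C[C@@H]12)c1ccccc1
F4 | step 6 | [(2R,3aS,4R,5R,7aS)-4,5-dihydroxy-2-(propan-2-yl)-3a,4,5,7a-tetrahydro-2H-1,3-benzodioxol-7a-yl]methyl benzoate, diol anti to the dioxolane | O=C(OC[C@@]1(O[C@H](C(C)C)O2)C=C[C@@H](O)[C@@H](O)[C@@H]12)c1ccccc1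
F5 | step 7 | [(2R,3aS,4R,5R,7aS)-5-hydroxy-2-(propan-2-yl)-4-(triethylsilyloxy)-3a,4,5,7a-tetrahydro-2H-1,3-benzodioxol-7a-yl]methyl benzoate, 3,4-cis alcohol | O=C(OC[C@@]1(O[C@H](C(C)C)O2)C=C[C@@H](O)[C@@H](O[Si](CC)(CC)CC)[C@@H]12)c1ccccc1
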